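The route rests on disconnecting the C1–C10 bond of ring A (eudesmane numbering) and closing it by a hydrogen-atom-transfer radical cyclization. Fe(acac)3/PhSiH3 converts the C9=C10 alkene of a preformed ring B into the tertiary C10 radical, which adds 6-endo to C1 of a C5-tethered vinyl ketone. One operation forms ring A and sets the quaternary, methyl-bearing C10 trans to the C5 hydroxyl. The step exploits that C10 is the methyl-substituted ring-fusion carbon next to the C5 carbinol and that C1 lies β to the C3 oxygen. The precursor is a monocyclic 4-hydroxycyclohexene carrying a cross-conjugated dienone at C5, an alkyne at C7 and a ketal at C8.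

Key step: step 9

Remark 1: atoms are numbered as in eudesmane (ring A = C1–C5, C10; ring B = C5–C10; C14 on C10, C15 on C4, C11–C13 on C7); α is the face of the 5-hydroxyl, β the face of the C10 methyl.
Remark 2 (assumption): the sense of induction in step 2 is taken by analogy with simpler cyclic enones; the ligand antipode that gives (5R)-4 is the one used.

Step 1
Reactants: 1 4-methoxy-2-methylphenol
Product: 2 4,4-dimethoxy-2-methylcyclohexa-2,5-dien-1-one
Conditions: PhI(OAc)2, MeOH, 0 °C
Reagents that add atoms: methanol, CO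
Why: Hypervalent-iodine oxidative dearomatization of the p-methoxyphenol traps the phenoxonium ion with methanol at the para carbon and should give the quinone monoketal; no stereocentre is formed.

Step 2
Reactants: 2 4,4-dimethoxy-2-methylcyclohexa-2,5-dien-1-one; 3 ethynyltri(propan-2-yl)silane
Product: 4 (5R)-4,4-dimethoxy-2-methyl-5-{[tri(propan-2-yl)silyl]ethynyl}cyclohex-2-en-1-one
Conditions: [Rh(OAc)(C2H4)2]2 (cat.), (R)-DTBM-SEGPHOS, 1,4-dioxane, 80 °C
Reagents that add atoms: ethynyltri(propan-2-yl)silane (3), C#C[Si](C(C)C)(C(C)C)C(C)C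
Why: Rhodium-catalysed asymmetric conjugate alkynylation: the rhodium acetylide should add to the less substituted enone of 2, and the chiral bisphosphine differentiates its enantiotopic faces, which sets the future C7 stereocentre.

Step 3
Reactants: 4 (5R)-alkynyl enone
Product: 5 (1R,4R,6S)-5,5-dimethoxy-1-methyl-4-{[tri(propan-2-yl)silyl]ethynyl}-7-oxabicyclo[4.1.0]heptan-2-one (oxirane trans to the alkynyl group)
Conditions: H2O2 (30% aq.), NaOH, MeOH, 0 °C
Reagents that add atoms: hydrogen peroxide, OO
Why: Weitz–Scheffer epoxidation of the remaining α-methyl enone; hydroperoxide should attack the β-carbon anti to the alkynyl group two carbons away (as with 5-substituted cyclohexenones), which places the oxirane on the α face.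

Step 4
Reactants: 6 acrolein
Product: 8 2-bromoprop-2-enal, via 2,3-dibromopropanal 7 (not isolated)
Conditions: Br2, CH2Cl2, −78 °C; then Et3N, −78 to 0 °C
Reagents that add atoms: bromine, BrBr
Why: Bromine addition to the alkene followed by E1cB loss of HBr from the α-bromo aldehyde should give the 2-bromo enal; no stereocentre is formed.

Step 5
Reactants: 8 2-bromoprop-2-enal; 9 vinylmagnesium bromide
Product: 10 2-bromopenta-1,4-dien-3-ol (racemic)
Conditions: THF, −78 °C; aq. NH4Cl
Reagents that add atoms: vinylmagnesium bromide (9), C=C[Mg]Br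
Why: 1,2-Addition of the vinyl Grignard reagent to the aldehyde at low temperature gives the bis-allylic alcohol; its carbinol centre is erased by oxidation in step 8.

Step 6
Reactants: 5 epoxy ketone; 10 2-bromopenta-1,4-dien-3-ol
Product: 11 (1R,2R,4R,6S)-2-(3-hydroxypenta-1,4-dien-2-yl)-5,5-dimethoxy-1-methyl-4-{[tri(propan-2-yl)silyl]ethynyl}-7-oxabicyclo[4.1.0]heptan-2-ol (both epimers at the side-chain carbinol)
Conditions: 10, n-BuLi then t-BuLi, THF, −78 °C; CeCl3; then 5, −78 °C; aq. NH4Cl
Reagents that add atoms: 2-bromopenta-1,4-dien-3-ol (10, as its dilithio derivative), C=CC(O)C(Br)=C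
Why: O-Deprotonation and bromine–lithium exchange give a vinyl dianion whose organocerium form should add 1,2 to the ketone without enolization; attack anti to the oxirane oxygen (Felkin–Anh and steric control) sets C5 with the hydroxyl on the α face and the carbon chain cis to the alkynyl group.

Step 7
Reactants: 11 epoxy diol
Product: 12 (1S,5R)-1-(3-hydroxypenta-1,4-dien-2-yl)-4,4-dimethoxy-2-methyl-5-{[tri(propan-2-yl)silyl]ethynyl}cyclohex-2-en-1-ol (both side-chain epimers)
Conditions: WCl6, n-BuLi, THF, −78 °C to rt; then 11, rt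
Reagents that add atoms: none
Why: Oxygen-atom transfer from the oxirane to low-valent tungsten chloride (epoxide deoxygenation) should unveil the C9=C10 alkene; the oxirane has served only to relay the configuration of C7 to C5.

Step 8
Reactants: 12 diene diol
Product: 13 2-[(1S,5R)-1-hydroxy-4,4-dimethoxy-2-methyl-5-{[tri(propan-2-yl)silyl]ethynyl}cyclohex-2-en-1-yl]penta-1,4-dien-3-one
Conditions: MnO2, CH2Cl2, rt
Reagents that add atoms: none
Why: MnO2 oxidizes only the activated bis-allylic secondary alcohol to the cross-conjugated dienone and leaves the tertiary alcohol untouched.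

Step 9
Reactants: 13 hydroxy dienone
Product: 14 5α-hydroxy-8,8-dimethoxy-10β-methyl-4-methylidene-7β-{[tri(propan-2-yl)silyl]ethynyl}-trans-decalin-3-one (eudesmane numbering)
Conditions: Fe(acac)3 (substoichiometric), PhSiH3, EtOH, 60 °C, high dilution
Reagents that add atoms: none
Why: Fe(acac)3/PhSiH3/EtOH forms an iron hydride that transfers a hydrogen atom to C9 of the electron-neutral trisubstituted C9=C10 alkene (Markovnikov MHAT); the tertiary C10 radical adds to the terminal carbon C1 of the vinyl ketone, and the resulting C2 α-keto radical is reduced to the iron enolate and protonated by ethanol. The closest known reaction type is the MHAT-initiated reductive olefin coupling run as an intramolecular Giese cyclization. Ring A closes in the 6-endo-trig mode, favoured over 5-exo attack at C2 because the nucleophilic tertiary radical seeks the β-carbon of the enone. The new quaternary stereocentre C10 is controlled by a chair–chair transition state: ring B is locked by the cis-related equatorial C7 alkynyl group and equatorial C4 tether (5-OH axial), so C1 bonds equatorially and the methyl group ends axial, anti to the hydroxyl (trans-decalin), as in radical polyene cyclizations. The step needs hydrogen-atom transfer to C9=C10 in preference to the two enone alkenes and the silylalkyne, which rests on the preference of the iron hydride for electron-neutral alkenes; high dilution suppresses intermolecular Giese addition.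

Step 10
Reactants: 14 decalin enone
Product: 15 3β,5α-dihydroxy-8,8-dimethoxy-10β-methyl-4-methylidene-7β-{[tri(propan-2-yl)silyl]ethynyl}-trans-decalin
Conditions: Me4NBH(OAc)3, MeCN/AcOH, −30 °C
Reagents that add atoms: none
Why: Evans–Saksena reduction: the acetoxyborohydride is bound by the axial 5α-hydroxyl and should deliver hydride to the α face of the C3 ketone, giving the 1,3-anti diol (3β-OH) by 1,2-reduction.

Step 11
Reactants: 15 diol; 16 angelic acid ((2Z)-2-methylbut-2-enoic acid)
Product: 17 3β-[(2Z)-2-methylbut-2-enoyloxy]-5α-hydroxy-8,8-dimethoxy-10β-methyl-4-methylidene-7β-{[tri(propan-2-yl)silyl]ethynyl}-trans-decalin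
Conditions: 16, 2,4,6-trichlorobenzoyl chloride, Et3N, toluene, rt; then 15, 80 °C
Reagents that add atoms: angelic acid (16), C/C=C(/C)C(=O)O
Why: Yamaguchi esterification through the mixed anhydride, run without DMAP to avoid Z-to-E isomerization, should acylate the secondary allylic 3β-hydroxyl while the tertiary 5α-hydroxyl stays free.

Step 12
Reactants: 17 angelate ketal
Product: 19 3β-angeloyloxy-5α,8β-dihydroxy-10β-methyl-4-methylidene-7β-{[tri(propan-2-yl)silyl]ethynyl}-trans-decalin, via 8-oxo angelate 18 (not isolated)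
Conditions: PPTS, acetone/H2O, 40 °C; concentrate; then NaBH4, MeOH, −20 °C
Reagents that add atoms: water, O
Why: Mild acid hydrolysis of the dimethyl ketal gives the 8-ketone, which is reduced at once to limit epimerization at C7; hydride should attack from the equatorial α face because the axial approach is blocked by the syn-axial 10β-methyl, giving the axial 8β-alcohol.

Step 13
Reactants: 19 silylalkyne diol
Product: 20 3β-angeloyloxy-7β-ethynyl-5α,8β-dihydroxy-10β-methyl-4-methylidene-trans-decalin
Conditions: TBAF, AcOH, THF, 0 °C to rt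
Reagents that add atoms: none
Why: Fluoride-mediated protodesilylation of the alkynylsilane, buffered with acetic acid to protect the angelate, frees the terminal alkyne.

Step 14
Reactants: 20 terminal alkyne diol
Product: 21 8β-acetoxy-3β-angeloyloxy-7β-ethynyl-5α-hydroxy-10β-methyl-4-methylidene-trans-decalin
Conditions: Ac2O, pyridine, DMAP (cat.), CH2Cl2, rt
Reagents that add atoms: acetic anhydride, CC(=O)OC(C)=O
Why: DMAP-catalysed acetylation of the secondary axial 8β-hydroxyl leaves the tertiary 5α-hydroxyl alone; acylating before the C12 ester exists prevents lactonization onto C12.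

Step 15
Reactants: 21 alkynyl acetate
Product: 22 methyl 8β-acetoxy-3β-[(2Z)-2-methylbut-2-enoyloxy]-5α-hydroxy-7αH-eudesma-4(15),11(13)-dien-12-oate (CNP0179024.1)
Conditions: Pd(OAc)2 (cat.), 2-(diphenylphosphino)pyridine, CH3SO3H (cat.), CO (10 bar), MeOH/CH2Cl2, 45 °C
Reagents that add atoms: carbon monoxide, [C-]#[O+]; methanol, CO
Why: Palladium-catalysed Markovnikov hydromethoxycarbonylation of the terminal alkyne (pyridylphosphine-ligated palladium places the ester on the internal carbon) should give the branched 2-substituted acrylate, i.e. the C11(=C13)–C12O2Me unit, without touching a stereocentre.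

Compound list
1 | 4-methoxy-2-methylphenol | COc1ccc(O)c(C)c1 | starting material
2 | 4,4-dimethoxy-2-methylcyclohexa-2,5-dien-1-one | COC1(OC)C=CC(=O)C(C)=C1 | intermediate
3 | ethynyltri(propan-2-yl)silane | C#C[Si](C(C)C)(C(C)C)C(C)C | starting material
4 | (5R)-4,4-dimethoxy-2-methyl-5-{[tri(propan-2-yl)silyl]ethynyl}cyclohex-2-en-1-one | CC1=CC(OC)(OC)[C@@H](C#C[Si](C(C)C)(C(C)C)C(C)C)CC1=O | intermediate
5 | (1R,4R,6S)-5,5-dimethoxy-1-methyl-4-{[tri(propan-2-yl)silyl]ethynyl}-7-oxabicyclo[4.1.0]heptan-2-one | C[C@@]12O[C@@H]1C(OC)(OC)[C@@H](C#C[Si](C(C)C)(C(C)C)C(C)C)CC2=O | intermediate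
6 | acrolein (prop-2-enal) | C=CC=O | starting material
7 | 2,3-dibromopropanal | O=CC(Br)CBr | intermediate
8 | 2-bromoprop-2-enal | C=C(Br)C=O | intermediate
9 | vinylmagnesium bromide | C=C[Mg]Br | starting material
10 | 2-bromopenta-1,4-dien-3-ol (racemic) | C=CC(O)C(Br)=C | intermediate
11 | (1R,2R,4R,6S)-2-(3-hydroxypenta-1,4-dien-2-yl)-5,5-dimethoxy-1-methyl-4-{[tri(propan-2-yl)silyl]ethynyl}-7-oxabicyclo[4.1.0]heptan-2-ol (side-chain carbinol epimers) | C=CC(O)C(=C)[C@]1(O)C[C@H](C#C[Si](C(C)C)(C(C)C)C(C)C)C(OC)(OC)[C@H]2O[C@@]12C | intermediate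
12 | (1S,5R)-1-(3-hydroxypenta-1,4-dien-2-yl)-4,4-dimethoxy-2-methyl-5-{[tri(propan-2-yl)silyl]ethynyl}cyclohex-2-en-1-ol (side-chain carbinol epimers) | C=CC(O)C(=C)[C@]1(O)C[C@H](C#C[Si](C(C)C)(C(C)C)C(C)C)C(OC)(OC)C=C1C | intermediate
13 | 2-[(1S,5R)-1-hydroxy-4,4-dimethoxy-2-methyl-5-{[tri(propan-2-yl)silyl]ethynyl}cyclohex-2-en-1-yl]penta-1,4-dien-3-one | C=CC(=O)C(=C)[C@]1(O)C[C@H](C#C[Si](C(C)C)(C(C)C)C(C)C)C(OC)(OC)C=C1C | intermediate
14 | 5α-hydroxy-8,8-dimethoxy-10β-methyl-4-methylidene-7β-{[tri(propan-2-yl)silyl]ethynyl}-trans-decalin-3-one | CC(C)[Si](C(C)C)(C(C)C)C#C[C@H]1C[C@@]2(O)C(=C)C(=O)CC[C@]2(C)CC1(OC)OC | intermediate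
15 | 3β,5α-dihydroxy-8,8-dimethoxy-10β-methyl-4-methylidene-7β-{[tri(propan-2-yl)silyl]ethynyl}-trans-decalin | CC(C)[Si](C(C)C)(C(C)C)C#C[C@H]1C[C@@]2(O)C(=C)[C@@H](O)CC[C@]2(C)CC1(OC)OC | intermediate
16 | angelic acid, (2Z)-2-methylbut-2-enoic acid | C/C=C(/C)C(=O)O | starting material
17 | 3β-angeloyloxy-5α-hydroxy-8,8-dimethoxy-10β-methyl-4-methylidene-7β-{[tri(propan-2-yl)silyl]ethynyl}-trans-decalin | CC(C)[Si](C(C)C)(C(C)C)C#C[C@H]1C[C@@]2(O)C(=C)[C@@H](OC(=O)/C(C)=C\C)CC[C@]2(C)CC1(OC)OC | intermediate
18 | 3β-angeloyloxy-5α-hydroxy-10β-methyl-4-methylidene-7β-{[tri(propan-2-yl)silyl]ethynyl}-trans-decalin-8-one | CC(C)[Si](C(C)C)(C(C)C)C#C[C@H]1C[C@@]2(O)C(=C)[C@@H](OC(=O)/C(C)=C\C)CC[C@]2(C)CC1=O | intermediate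
19 | 3β-angeloyloxy-5α,8β-dihydroxy-10β-methyl-4-methylidene-7β-{[tri(propan-2-yl)silyl]ethynyl}-trans-decalin | CC(C)[Si](C(C)C)(C(C)C)C#C[C@H]1C[C@@]2(O)C(=C)[C@@H](OC(=O)/C(C)=C\C)CC[C@]2(C)C[C@H]1O | intermediate
20 | 3β-angeloyloxy-7β-ethynyl-5α,8β-dihydroxy-10β-methyl-4-methylidene-trans-decalin | C#C[C@H]1C[C@@]2(O)C(=C)[C@@H](OC(=O)/C(C)=C\C)CC[C@]2(C)C[C@H]1O | intermediate
21 | 8β-acetoxy-3β-angeloyloxy-7β-ethynyl-5α-hydroxy-10β-methyl-4-methylidene-trans-decalin | C#C[C@H]1C[C@@]2(O)C(=C)[C@@H](OC(=O)/C(C)=C\C)CC[C@]2(C)C[C@H]1OC(C)=O | intermediate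
22 | methyl 8β-acetoxy-3β-[(2Z)-2-methylbut-2-enoyloxy]-5α-hydroxy-7αH-eudesma-4(15),11(13)-dien-12-oate (CNP0179024.1) | C=C(C(=O)OC)[C@H]1C[C@@]2(O)C(=C)[C@@H](OC(=O)/C(C)=C\C)CC[C@]2(C)C[C@H]1OC(C)=O | target

Total step count: 15. Longest linear sequence: 13 steps (steps 1, 2, 3 and 6 to 15, from 1 to 22); steps 4 and 5 form the side branch that supplies 10.

Steps most likely to fail

Step 9 (key step). Hydrogen-atom transfer may go to the vinyl ketone or the α-methylene ketone instead of C9=C10, so that the dienone is reduced before it cyclizes, and the axial ketal oxygen may erode the preference for the trans ring fusion. The fallback makes the C10 radical without a metal hydride, by titanocene-mediated reductive opening of the oxirane (Nugent–RajanBabu reaction). It sets out from 11: MnO2 oxidation gives the epoxy dienone F1. Cp2TiCl (trivalent titanium, from Cp2TiCl2 and Zn in THF) opens the oxirane at the tertiary carbon, and the C10 radical cyclizes 6-endo onto the vinyl ketone to give the 9α-hydroxy decalin enone F2. Me4NBH(OAc)3 reduction gives the 3β,5α,9α-triol F3, and Yamaguchi esterification at the unhindered 3β-hydroxyl gives the angelate F4. PPTS hydrolysis of the ketal gives the 9α-hydroxy 8-ketone F5, and SmI2 (THF/MeOH, −78 °C) cleaves its C9–O bond. This returns the route at 18, which is reduced with NaBH4 as in step 12.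

Step 7. Oxygen transfer from the hindered oxirane may stall, or the Lewis-acidic tungsten chlorides may ionize the allylic alcohols or the ketal. The fallback replaces the stoichiometric low-valent metal by catalytic oxygen-atom transfer to a phosphine on a protected substrate. It sets out from 11: TMSOTf/2,6-lutidine gives the bis(trimethylsilyl) ether F6. MeReO3 (cat.) with PPh3 in benzene passes the oxirane oxygen to phosphorus and gives the silylated diene F7; silylation blocks rhenium-catalysed 1,3-transposition of the allylic alcohols. K2CO3/MeOH removes both silyl groups and returns the route at 12.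

Step 2. The rhodium acetylide may be consumed by alkyne oligomerization before it adds to the hindered, cross-conjugated ketal, or face selection may be poor. The fallback uses a preformed alkynyl donor under nickel catalysis: dimethyl{[tri(propan-2-yl)silyl]ethynyl}aluminium (from 3, n-BuLi and Me2AlCl) with Ni(acac)2 and a chiral bis(oxazoline) ligand in an asymmetric conjugate addition. It sets out from 2 and returns at 4; no further compound is made (F0).

Further compounds
F1 | step 9 | 2-[(1R,2R,4R,6S)-2-hydroxy-5,5-dimethoxy-1-methyl-4-{[tri(propan-2-yl)silyl]ethynyl}-7-oxabicyclo[4.1.0]heptan-2-yl]penta-1,4-dien-3-one | C=CC(=O)C(=C)[C@]1(O)C[C@H](C#C[Si](C(C)C)(C(C)C)C(C)C)C(OC)(OC)[C@H]2O[C@@]12C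
F2 | step 9 | 5α,9α-dihydroxy-8,8-dimethoxy-10β-methyl-4-methylidene-7β-{[tri(propan-2-yl)silyl]ethynyl}-trans-decalin-3-one | CC(C)[Si](C(C)C)(C(C)C)C#C[C@H]1C[C@@]2(O)C(=C)C(=O)CC[C@]2(C)[C@H](O)C1(OC)OC
F3 | step 9 | 3β,5α,9α-trihydroxy-8,8-dimethoxy-10β-methyl-4-methylidene-7β-{[tri(propan-2-yl)silyl]ethynyl}-trans-decalin | CC(C)[Si](C(C)C)(C(C)C)C#C[C@H]1C[C@@]2(O)C(=C)[C@@H](O)CC[C@]2(C)[C@H](O)C1(OC)OC
F4 | step 9 | 3β-angeloyloxy-5α,9α-dihydroxy-8,8-dimethoxy-10β-methyl-4-methylidene-7β-{[tri(propan-2-yl)silyl]ethynyl}-trans-decalin | CC(C)[Si](C(C)C)(C(C)C)C#C[C@H]1C[C@@]2(O)C(=C)[C@@H](OC(=O)/C(C)=C\C)CC[C@]2(C)[C@H](O)C1(OC)OC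
F5 | step 9 | 3β-angeloyloxy-5α,9α-dihydroxy-10β-methyl-4-methylidene-7β-{[tri(propan-2-yl)silyl]ethynyl}-trans-decalin-8-one | CC(C)[Si](C(C)C)(C(C)C)C#C[C@H]1C[C@@]2(O)C(=C)[C@@H](OC(=O)/C(C)=C\C)CC[C@]2(C)[C@H](O)C1=O
F6 | step 7 | bis(trimethylsilyl) ether of 11 | C=CC(O[Si](C)(C)C)C(=C)[C@]1(O[Si](C)(C)C)C[C@H](C#C[Si](C(C)C)(C(C)C)C(C)C)C(OC)(OC)[C@H]2O[C@@]12C
F7 | step 7 | bis(trimethylsilyl) ether of 12 | C=CC(O[Si](C)(C)C)C(=C)[C@]1(O[Si](C)(C)C)C[C@H](C#C[Si](C(C)C)(C(C)C)C(C)C)C(OC)(OC)C=C1C
F0 | step 2 | none | none
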